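Remark on conventions: all intermediates carry the target's locants (C1–C10 ring, C11/C12/C13 lactone carbons, C14 on C10, C15 on C4); "ring-cis" means that the two ring bonds of an olefin are cis.
Remark on materials: (S)-epichlorohydrin, ethyl 2-(hydroxymethyl)acrylate, 4-methyl hydrogen itaconate and (S)-4-benzyl-1,3-thiazolidine-2-thione are assumed to be purchasable.

## Analysis of the target

The target is a germacranolide: a cyclodeca-1(10),4-diene (C1–C10) fused at C6/C7 to an α-methylene-γ-butyrolactone (C11, C12, C13). Both ring olefins are trisubstituted and ring-cis (C2 cis to C9 on C1=C10, C3 cis to C6 on C4=C5); their CIP descriptors are E only because C14 and C15 outrank the ring methylenes. There are four stereocentres: C2 (S, free allylic hydroxyl), C6 (R, lactone oxygen), C7 (R) and C8 (R, isovalerate). O6 and C11 are trans on the ring, O8 is cis to C11, and C2 is separated from the C6–C8 triad by the C1=C10 olefin on one side and C3–C5 on the other. Sensitive groups are the conjugated C14 aldehyde, the exocyclic methylene lactone (a Michael acceptor), the allylic C15 acetate that must be told apart from the C12 and C14 oxygens, a hindered secondary ester and the free C2 carbinol next to the enal. The difficulties are the ten-membered ring (entropy and transannular strain), two trisubstituted olefins of fixed geometry that each carry an oxidised one-carbon branch, and the relay of configuration between C2 and the distant C6–C8 block. The strategy rests on the array C8(O)–C9H2–C10(C14)=C1H–C2 inside the carbocycle. This is a homoallylic alcohol whose olefin carries its branch on the internal carbon, i.e. the retron of the addition of a C1-borylated, 2-substituted allyl unit to a C8 aldehyde. Made the ring-closing event, that addition gives the C8–C9 ring bond, the C8 carbinol and the ring-cis C1=C10 olefin from one transition state.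

## Retrosynthetic reasoning

40 to 37. The lactone carbonyl (C12) and the C14 aldehyde are both oxidised forms of primary allylic alcohols, and O6 is 1,4 to C12. The lactone and the enal are therefore traced back to tetraol 37 and one chemoselective oxidation. This keeps the Michael-acceptor lactone and the enal out of every earlier step.

37 to 33. The two esters are cut next. In 33 the C8 hydroxyl is the only free one, so the isovalerate goes on first (34). C15 is carried as a 4-methoxybenzyl ether, the one group removable beside four silyl ethers (35), and is then acetylated (36). The allylic acetate is deliberately not carried through the ring closure: an allylic acetate can itself undergo copper–boryl substitution, and it would not survive the hydride that frees C8.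

33 to 31 (key disconnection). The C8–C9 bond is cut and the olefin moved from C1=C10 to C10=C9, placing boron on C1. This cut is chosen because it is the only ring bond whose formation also sets a stereocentre (C8) and a ring olefin geometry (C1=C10). The forward reaction must add C9 of the allylboronate to the C8 aldehyde intramolecularly through a closed chair, so that the C1 configuration is translated into C8 and into the ring-cis olefin. In 31, C11–C13 are kept as a silyloxy-propenyl group so that the C8 aldehyde is not an acidic β-formyl lactone.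

31 to 29. The aldehyde is released last, from Weinreb amide 30 by hydride, because an α-alkenyl, β-silyloxy aldehyde tolerates neither base nor storage. The C1–B bond of 30 is traced to the primary allylic carbonate 29 by copper-catalysed γ-borylation. This creates the boron-bearing centre and the C10=C9 methylene in one step, under the influence of the neighbouring C2 stereocentre and a chiral ligand.

29 to 19 + 25. C6–C7 is cut as an aldol bond. A chromium-mediated allylation of the C6 enal would give the right anti relationship, but C6 has no stereocentre nearer than C2, so it would give both enantiomeric C6/C7 pairs. An auxiliary-controlled syn-aldol between enal 19 and thioimide 25 fixes C6 and C7 absolutely. The adduct 27 is converted to Weinreb amide 28 and silylated (29), so C8 already has the oxidation level the key step needs.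

19 to 10 + 13. The C1=C10 olefin of 19 carries two different oxygenated arms. Its geometry is secured through a ring: butenolide 15, from ring-closing metathesis of acrylate 14 (alcohol 10 + acid 13), ties the future C9 to O2 and hence cis to C2. Reduction (16), carbonate formation at the primary hydroxyl (17), silylation (18) and oxidation of the C6 silyl ether give 19.

10 to 5 + 6. C3–C4 is cut between an alkenyl nucleophile and the epoxide carbon of (S)-epichlorohydrin 6, which supplies C1–C3 and the C2 stereocentre from the chiral pool. The chlorohydrin 8 is homologated to the vinyl carbinol 10 with a sulfonium ylide by way of epoxide 9.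

5 to 1. The ring-cis C4=C5 geometry is traced to the alkyne of 1. Directed trans-hydroalumination and iodination of the mono-ether 2 give iodide 4, in which iodine holds the place of C3 cis to C6.

Side chains. Thioimide 25 comes from acid 23 and auxiliary 24, and 23 from itaconate 20 by reduction, silylation and saponification (21, 22). Acid 13 comes from hydroxy ester 11 via 12.

## Alternatives that were turned down

Alternative 1: The ten-membered ring is traced to a six-membered carbocycle in which C5–C10 is still a bond and C2–C3 is not. In the forward direction an anionic oxy-Cope rearrangement (potassium amide base, crown ether) forms C2–C3, breaks C5–C10 and opens the ring; the C10 enolate is trapped as the enol triflate A1. In its favour, this is the best-precedented entry to cyclodeca-1,5-dienes, the ring strain is paid for by the alkoxide, and no high dilution is needed. On precedent it is stronger than the chosen route. Against it for this target: the cyclohexane needs five stereocentres and a geometrically defined enol ether, since C2 is only created in the rearrangement. The cis-dialkenyl arrangement delivers C1=C10 as the ring-trans enol triflate, whereas the target is ring-cis, so the olefin must be isomerised after C14 has been added by carbonylation. C2 and C15 both emerge as 4-methoxybenzyl ethers and must still be differentiated. The chosen strategy instead has C14 in place before ring closure and sets the C1=C10 geometry and C8 in the ring-forming step, with a five-step endgame.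

Alternative 2: C6–C7 is cut and the carbocycle is traced to a thirteen-membered cyclic bis-allylic ether (O linking C6 and C13). In the forward direction an alkyllithium deprotonates C6 and the anion attacks C7 in a [2,3] shift that breaks O–C13 and contracts the ring, giving cyclodecadienol A2 with the C11=C13 methylene. In its favour, macro-etherification to a thirteen-membered ring is easy, and the contraction makes the C6 carbinol, C7 and the exocyclic methylene at once. This type of ring contraction to ten-membered carbocycles is known, so it too is ahead of the chosen route in precedent. Against it: deprotonation must choose C6 over C13; the strongly basic conditions exclude esters and the carbonate-type groups; C6/C7 depend on transannular induction from C2 and C8; and A2 is the C8 epimer, so an inversion at a hindered ring carbinol is added to a long protecting-group endgame (five different groups). The chosen strategy delivers all four stereocentres with the correct configuration and closes the ring under neutral conditions.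

Alternative 3: C1–C2 is cut. In the forward direction a C1 alkenyl iodide is converted by divalent chromium chloride, a nickel co-catalyst and a chiral sulfonamide ligand into an alkenylchromium that adds to a C2 aldehyde, closing the ring to A3. It is clearly stronger in two respects: chromium-mediated macrocyclisations are established and tolerate the complete lactone and both esters, and only two steps (desilylation, oxidation of C14) remain after A3. Against it: the C2 configuration must be imposed by the ligand against the conformational preference of a strained ten-membered transition state. The seco aldehyde is a β,γ-unsaturated aldehyde (C3 between CHO and C4=C5) that conjugates readily. The electrophilic methylene lactone has to be carried through the fragment assembly, and the ring-cis trisubstituted alkenyl iodide must be made geometrically pure. The chosen strategy takes C2 from the chiral pool and lets one sp3 boron centre dictate both C8 and the olefin geometry in a closed transition state, at the price of a ring closure without precedent at this ring size.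

Key step: step 23

## Route

Step 1
Reactants: 1 2-butyne-1,4-diol
Product: 2 4-[(4-methoxybenzyl)oxy]but-2-yn-1-ol
Conditions: NaH (1 equiv), 4-methoxybenzyl chloride (1 equiv), Bu4NI (cat.), THF/DMF, 0 °C → rt; 1 in threefold excess
Reagents that add atoms: 4-methoxybenzyl chloride, COc1ccc(CCl)cc1
Why: Williamson mono-etherification of a symmetric diol; the excess of 1 suppresses the bis-ether and is removed with water.

Step 2
Reactants: 2 4-[(4-methoxybenzyl)oxy]but-2-yn-1-ol
Product: 4 (Z)-3-iodo-4-[(4-methoxybenzyl)oxy]but-2-en-1-ol, via alkenylalanate 3 (not isolated)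
Conditions: NaAlH2(OCH2CH2OMe)2, THF, 0 °C; then I2, −78 → 0 °C
Reagents that add atoms: iodine, II
Why: Hydroxyl-directed trans-hydroalumination puts hydride on the carbon next to the free carbinol (C5) and aluminium on C4 in the chelate 3; iodinolysis with retention gives the (Z)-iodide. Iodine stands where C3 will be, cis to C6, so the ring-cis C4=C5 geometry is fixed here.

Step 3
Reactants: 4 (Z)-3-iodo-4-[(4-methoxybenzyl)oxy]but-2-en-1-ol
Product: 5 (Z)-triethyl({3-iodo-4-[(4-methoxybenzyl)oxy]but-2-en-1-yl}oxy)silane
Conditions: Et3SiCl, imidazole, CH2Cl2, 0 °C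
Reagents that add atoms: chlorotriethylsilane, CC[Si](Cl)(CC)CC
Why: Silylation of the primary allylic alcohol; the triethylsilyl group is chosen because it can later be oxidised off C6 beside tert-butyldimethylsilyl ethers.

Step 4
Reactants: 5 (Z)-triethyl({3-iodo-4-[(4-methoxybenzyl)oxy]but-2-en-1-yl}oxy)silane; 6 (S)-epichlorohydrin
Product: 8 (2S,4E)-1-chloro-4-{[(4-methoxybenzyl)oxy]methyl}-6-[(triethylsilyl)oxy]hex-4-en-2-ol, via alkenyllithium 7 (not isolated)
Conditions: t-BuLi (2 equiv), Et2O, −78 °C; then BF3·OEt2, 6, −78 °C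
Reagents that add atoms: none
Why: Iodine–lithium exchange proceeds with retention of olefin geometry, and the BF3-activated epoxide is opened at its unsubstituted carbon (C3–C4 bond). C2 is taken unchanged from 6; the chloride survives at −78 °C.

Step 5
Reactants: 8 (2S,4E)-1-chloro-4-{[(4-methoxybenzyl)oxy]methyl}-6-[(triethylsilyl)oxy]hex-4-en-2-ol
Product: 10 (3S,5E)-5-{[(4-methoxybenzyl)oxy]methyl}-7-[(triethylsilyl)oxy]hepta-1,5-dien-3-ol, via epoxide 9 (not isolated)
Conditions: Me3SI, n-BuLi (excess ylide), THF, −10 °C → rt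
Reagents that add atoms: trimethylsulfonium iodide, C[S+](C)C.[I-]
Why: The alkoxide closes to the terminal epoxide 9; dimethylsulfonium methylide opens it at C1 and the betaine loses dimethyl sulfide, a one-carbon homologation of an epoxide to an allylic alcohol. The C2–O bond is never broken, so C2 keeps its configuration.

Step 6
Reactants: 11 ethyl 2-(hydroxymethyl)acrylate
Product: 12 ethyl 2-({[tert-butyl(dimethyl)silyl]oxy}methyl)acrylate
Conditions: t-BuMe2SiCl, imidazole, DMF, 0 °C → rt
Reagents that add atoms: tert-butyl(chloro)dimethylsilane, CC(C)(C)[Si](C)(C)Cl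
Why: Standard silylation of a primary allylic alcohol; this oxygen becomes O14.

Step 7
Reactants: 12 ethyl 2-({[tert-butyl(dimethyl)silyl]oxy}methyl)acrylate
Product: 13 2-({[tert-butyl(dimethyl)silyl]oxy}methyl)acrylic acid
Conditions: LiOH, THF/H2O, 0 °C; then aq. HCl to pH 4
Reagents that add atoms: none
Why: Saponification of an ester without α-hydrogen; cold, brief acidification spares the silyl ether.

Step 8
Reactants: 10 (3S,5E)-5-{[(4-methoxybenzyl)oxy]methyl}-7-[(triethylsilyl)oxy]hepta-1,5-dien-3-ol; 13 2-({[tert-butyl(dimethyl)silyl]oxy}methyl)acrylic acid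
Product: 14 (3S,5E)-5-{[(4-methoxybenzyl)oxy]methyl}-7-[(triethylsilyl)oxy]hepta-1,5-dien-3-yl 2-({[tert-butyl(dimethyl)silyl]oxy}methyl)prop-2-enoate
Conditions: DCC, DMAP (cat.), CH2Cl2, 0 °C → rt
Reagents that add atoms: none
Why: Steglich esterification of the secondary alcohol; acylation at oxygen does not touch C2.

Step 9
Reactants: 14 (3S,5E)-5-{[(4-methoxybenzyl)oxy]methyl}-7-[(triethylsilyl)oxy]hepta-1,5-dien-3-yl 2-({[tert-butyl(dimethyl)silyl]oxy}methyl)prop-2-enoate
Product: 15 (5S)-3-({[tert-butyl(dimethyl)silyl]oxy}methyl)-5-[(2E)-2-{[(4-methoxybenzyl)oxy]methyl}-4-[(triethylsilyl)oxy]but-2-en-1-yl]furan-2(5H)-one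
Conditions: second-generation Grubbs catalyst (H2IMes)(PCy3)Cl2Ru=CHPh (5 mol%), toluene, 80 °C
Reagents that add atoms: none
Why: Ring-closing metathesis of an allyl 2-substituted acrylate to a butenolide with loss of ethene; the trisubstituted C4=C5 olefin cannot compete with five-ring formation. The lactone ring forces the carbonyl carbon (future C9) cis to C2 on C1=C10, so the two arms on C10 are differentiated without an E/Z problem.

Step 10
Reactants: 15 (5S)-3-({[tert-butyl(dimethyl)silyl]oxy}methyl)-5-[(2E)-2-{[(4-methoxybenzyl)oxy]methyl}-4-[(triethylsilyl)oxy]but-2-en-1-yl]furan-2(5H)-one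
Product: 16 (2E,4S,6E)-2-({[tert-butyl(dimethyl)silyl]oxy}methyl)-6-{[(4-methoxybenzyl)oxy]methyl}-8-[(triethylsilyl)oxy]octa-2,6-diene-1,4-diol
Conditions: i-Bu2AlH (excess), CH2Cl2, −78 → 0 °C; aq. potassium sodium tartrate
Reagents that add atoms: none
Why: 1,2-Reduction of the unsaturated lactone to the ene-1,4-diol; neutral tartrate work-up avoids dehydration to a furan.

Step 11
Reactants: 16 (2E,4S,6E)-2-({[tert-butyl(dimethyl)silyl]oxy}methyl)-6-{[(4-methoxybenzyl)oxy]methyl}-8-[(triethylsilyl)oxy]octa-2,6-diene-1,4-diol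
Product: 17 (2E,4S,6E)-2-({[tert-butyl(dimethyl)silyl]oxy}methyl)-4-hydroxy-6-{[(4-methoxybenzyl)oxy]methyl}-8-[(triethylsilyl)oxy]octa-2,6-dien-1-yl methyl carbonate
Conditions: ClCO2Me (1.1 equiv), pyridine, CH2Cl2, −20 °C
Reagents that add atoms: methyl chloroformate, COC(=O)Cl
Why: Chemoselective carbonate formation at the primary allylic hydroxyl (C9) over the hindered secondary C2 hydroxyl at low temperature.

Step 12
Reactants: 17 (2E,4S,6E)-2-({[tert-butyl(dimethyl)silyl]oxy}methyl)-4-hydroxy-6-{[(4-methoxybenzyl)oxy]methyl}-8-[(triethylsilyl)oxy]octa-2,6-dien-1-yl methyl carbonate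
Product: 18 (2E,4S,6E)-4-{[tert-butyl(dimethyl)silyl]oxy}-2-({[tert-butyl(dimethyl)silyl]oxy}methyl)-6-{[(4-methoxybenzyl)oxy]methyl}-8-[(triethylsilyl)oxy]octa-2,6-dien-1-yl methyl carbonate
Conditions: t-BuMe2SiOTf, 2,6-lutidine, CH2Cl2, −78 °C
Reagents that add atoms: tert-butyldimethylsilyl trifluoromethanesulfonate, CC(C)(C)[Si](C)(C)OS(=O)(=O)C(F)(F)F
Why: Silylation of the secondary allylic alcohol with a silyl triflate and a hindered base; carbonate and the other ethers are inert.

Step 13
Reactants: 18 (2E,4S,6E)-4-{[tert-butyl(dimethyl)silyl]oxy}-2-({[tert-butyl(dimethyl)silyl]oxy}methyl)-6-{[(4-methoxybenzyl)oxy]methyl}-8-[(triethylsilyl)oxy]octa-2,6-dien-1-yl methyl carbonate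
Product: 19 (2E,4S,6E)-4-{[tert-butyl(dimethyl)silyl]oxy}-2-({[tert-butyl(dimethyl)silyl]oxy}methyl)-6-{[(4-methoxybenzyl)oxy]methyl}-8-oxoocta-2,6-dien-1-yl methyl carbonate
Conditions: (COCl)2, DMSO, CH2Cl2, −78 → −30 °C; then Et3N, −78 °C
Reagents that add atoms: none
Why: Swern oxidation applied directly to a primary triethylsilyl ether: the chlorosulfonium salt removes the triethylsilyl group and oxidises C6 to the enal, while tert-butyldimethylsilyl ethers stay. The cold, brief base treatment leaves the C4=C5 geometry intact.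

Step 14
Reactants: 20 4-methyl hydrogen itaconate (2-methylidenebutanedioic acid 4-methyl ester)
Product: 21 methyl 3-(hydroxymethyl)but-3-enoate
Conditions: BH3·SMe2 (1.05 equiv), THF, −10 → 0 °C; MeOH quench
Reagents that add atoms: none
Why: Borane reduces a carboxylic acid much faster than an ester or an electron-poor olefin, giving the allylic alcohol that becomes C12.

Step 15
Reactants: 21 methyl 3-(hydroxymethyl)but-3-enoate
Product: 22 methyl 3-({[tert-butyl(dimethyl)silyl]oxy}methyl)but-3-enoate
Conditions: t-BuMe2SiCl, imidazole, DMF, 0 °C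
Reagents that add atoms: tert-butyl(chloro)dimethylsilane, CC(C)(C)[Si](C)(C)Cl
Why: Prompt silylation prevents lactonisation of the γ-hydroxy ester.

Step 16
Reactants: 22 methyl 3-({[tert-butyl(dimethyl)silyl]oxy}methyl)but-3-enoate
Product: 23 3-({[tert-butyl(dimethyl)silyl]oxy}methyl)but-3-enoic acid
Conditions: LiOH, THF/H2O, 0 °C; then aq. HCl to pH 4
Reagents that add atoms: none
Why: Saponification at 0 °C; the short, cold treatment keeps the olefin out of conjugation.

Step 17
Reactants: 23 3-({[tert-butyl(dimethyl)silyl]oxy}methyl)but-3-enoic acid; 24 (S)-4-benzyl-1,3-thiazolidine-2-thione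
Product: 25 (S)-4-benzyl-3-[3-({[tert-butyl(dimethyl)silyl]oxy}methyl)but-3-enoyl]-1,3-thiazolidine-2-thione
Conditions: DCC, DMAP (cat.), CH2Cl2, 0 °C
Reagents that add atoms: none
Why: Carbodiimide N-acylation of the thiazolidinethione, the usual entry to these thioimides.

Step 18
Reactants: 25 (S)-4-benzyl-3-[3-({[tert-butyl(dimethyl)silyl]oxy}methyl)but-3-enoyl]-1,3-thiazolidine-2-thione; 19 (2E,4S,6E)-4-{[tert-butyl(dimethyl)silyl]oxy}-2-({[tert-butyl(dimethyl)silyl]oxy}methyl)-6-{[(4-methoxybenzyl)oxy]methyl}-8-oxoocta-2,6-dien-1-yl methyl carbonate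
Product: 27 syn-aldol adduct (C8 thioimide; free C6-OH; C7 bearing the 3-silyloxyprop-1-en-2-yl group; 2S 6R 7S), via titanium enolate 26 (not isolated)
Conditions: 25, TiCl4, i-Pr2NEt, N-methyl-2-pyrrolidinone, CH2Cl2, 0 °C; then 19, −78 → −40 °C
Reagents that add atoms: none
Why: Crimmins titanium-enolate aldol: the (Z)-chlorotitanium enolate 26 reacts at its α-carbon with the enal through a non-chelated chair, and the benzyl group of the auxiliary blocks one enolate face (Evans-syn sense). C6 and C7 are both set here, with O6 and C11 syn along C5–C8, which is the trans lactone fusion of the target.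

Step 19
Reactants: 27 syn-aldol adduct (C8 thioimide; free C6-OH)
Product: 28 Weinreb amide (C8 N-methoxy-N-methylamide; free C6-OH; 2S 6R 7S)
Conditions: MeNHOMe·HCl, imidazole, CH2Cl2, rt
Reagents that add atoms: N,O-dimethylhydroxylamine hydrochloride, CNOC.Cl
Why: The thiazolidinethione is an activated amide that is displaced by the hydroxylamine under near-neutral conditions; the carbonate is not attacked and 24 is recovered.

Step 20
Reactants: 28 Weinreb amide (free C6-OH)
Product: 29 Weinreb amide with C6 silyl ether (C9 methyl carbonate; 2S 6R 7S)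
Conditions: t-BuMe2SiOTf, 2,6-lutidine, CH2Cl2, −78 → 0 °C
Reagents that add atoms: tert-butyldimethylsilyl trifluoromethanesulfonate, CC(C)(C)[Si](C)(C)OS(=O)(=O)C(F)(F)F
Why: Silylation of the hindered secondary allylic alcohol with the silyl triflate; this blocks retro-aldol cleavage in the later steps.

Step 21
Reactants: 29 Weinreb amide with C6 silyl ether (C9 methyl carbonate)
Product: 30 C1 pinacolboronate (1S 2S 6R 7S; C10=C9 methylene; C8 Weinreb amide)
Conditions: CuCl (5 mol%), QuinoxP* (5 mol%; enantiomer matched to the substrate bias), KOt-Bu (5 mol%), B2pin2, THF, 0 °C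
Reagents that add atoms: bis(pinacolato)diboron, CC1(C)OB(OC1(C)C)B1OC(C)(C)C(C)(C)O1
Why: Copper-catalysed γ-selective boryl substitution (SN2') of an allylic carbonate: the copper–boryl adds across C1=C10 with boron on C1, and β-elimination of the carbonate leaves the C10=C9 methylene. The CH2 arm cis to C2 holds C2–H in the olefin plane (A(1,3) strain), so boron is delivered to the face opposite the C3 chain, giving the 1,2-syn (1S,2S) boronate; the chiral bisphosphine reinforces this. The released methoxide is taken up by boron, so no free base attacks the amide or the silyl ethers.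

Step 22
Reactants: 30 C1 pinacolboronate (C8 Weinreb amide)
Product: 31 seco aldehyde (C8 aldehyde; 1S C1 pinacolboronate; C10=C9 methylene; C2 and C6 silyl ethers; C15 4-methoxybenzyl ether; 2S 6R 7S)
Conditions: i-Bu2AlH, THF, −78 °C; aq. potassium sodium tartrate, 0 °C; used at once as a dilute solution
Reagents that add atoms: none
Why: A Weinreb amide is reduced to a stable aluminium chelate that releases the aldehyde only on hydrolysis, so there is no over-reduction and no base to conjugate the α-alkenyl aldehyde or eliminate the β-silyloxy group. Pinacol boronates are inert to the hydride at −78 °C.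

Step 23
Reactants: 31 seco aldehyde (C8 aldehyde; 1S C1 pinacolboronate)
Product: 33 cyclodeca-1(10),4-dien-8-ol (2S 6R 7R 8R; both ring olefins ring-cis; free C8-OH; C2 C6 C12 C14 silyl ethers; C15 4-methoxybenzyl ether), via borate ester 32 (not isolated)
Conditions: toluene, 0.002 M, 25 → 60 °C; then aq. NaHCO3
Reagents that add atoms: none
Why: Proposed new method: the aldehyde oxygen of 31 binds boron and C9 attacks C8 through a six-membered chair (B, O, C8, C9, C10, C1), which forms C8–C9, shifts the olefin to C1=C10 and leaves borate 32, hydrolysed on work-up. The closest known chemistry is the bimolecular allylboration of aldehydes by α-substituted allyl pinacolboronates with 1,3-chirality transfer (including double-allylboration routes to 2-ene-1,5-diols) and ring-closing allylborations to five- to seven-membered rings; a ten-membered closure has not been shown. The carbocycle closes in a 10-exo-trig sense at the C8 carbonyl, with the new ring fused to the chair along C8–C9–C10–C1. C8 is controlled by the boron-bearing C1: with (1S), the C2 arm axial and C7 equatorial, C9 reaches the aldehyde face that gives (8R). The same axial C2 arm ends up cis to C9 on the new double bond, which is the ring-cis C1=C10 olefin with C14 trans to C2. The axial position is preferred because an equatorial C2 arm would clash with the pinacol methyl groups and with the C14 arm on C10. The step needs ring closure to beat bimolecular addition and the C2-axial chair to beat the C2-equatorial one (ring-trans olefin, 8S); high dilution and the turn imposed by the ring-cis C4=C5 olefin serve the first, the pinacol ester and the 2-substituted allyl unit the second. No acid or base is present, so C7 keeps its configuration.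

Step 24
Reactants: 33 cyclodeca-1(10),4-dien-8-ol (free C8-OH)
Product: 34 C8 isovalerate (C15 4-methoxybenzyl ether; four silyl ethers)
Conditions: isovaleryl chloride, pyridine, DMAP, CH2Cl2, 0 °C → rt
Reagents that add atoms: 3-methylbutanoyl chloride, CC(C)CC(=O)Cl
Why: DMAP-catalysed acylation of the only free hydroxyl; retention at C8.

Step 25
Reactants: 34 C8 isovalerate (C15 4-methoxybenzyl ether)
Product: 35 C15 primary allylic alcohol (C8 isovalerate; four silyl ethers)
Conditions: DDQ, CH2Cl2/pH 7 buffer, 0 °C
Reagents that add atoms: none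
Why: Oxidative cleavage of the 4-methoxybenzyl ether by hydride abstraction and hydrolysis; silyl ethers, the ester and the olefins are not affected at 0 °C.

Step 26
Reactants: 35 C15 primary allylic alcohol
Product: 36 C15 acetate (C8 isovalerate; C2 C6 C12 C14 silyl ethers)
Conditions: Ac2O, pyridine, DMAP (cat.), CH2Cl2, 0 °C
Reagents that add atoms: acetic anhydride, CC(=O)OC(C)=O
Why: Acetylation of the single free primary alcohol; this marks C15 off from C12 and C14 before they are unmasked.

Step 27
Reactants: 36 C15 acetate (four silyl ethers)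
Product: 37 tetraol (free C2 C6 C12 C14 hydroxyls; C15 acetate; C8 isovalerate)
Conditions: HF·pyridine, pyridine, THF, 0 °C → rt
Reagents that add atoms: none
Why: Buffered fluoride cleaves all four tert-butyldimethylsilyl ethers; the mildly acidic medium avoids acyl migration of the two esters.

Step 28
Reactants: 37 tetraol (free C2 C6 C12 C14 hydroxyls)
Product: 40 target CNP0524123.1, via dialdehyde 38 (not isolated), via lactol 39 (not isolated)
Conditions: TEMPO (20 mol%), PhI(OAc)2 (3.3 equiv), CH2Cl2, rt
Reagents that add atoms: none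
Why: Oxoammonium oxidation is selective for primary over secondary alcohols: C14 gives the enal and C12 the 2-methylene aldehyde 38, which O6 captures as lactol 39. The same oxidant takes 39 to the α-methylene lactone, while the secondary C2 carbinol reacts much more slowly.

## Compound list

1 | 2-butyne-1,4-diol | OCC#CCO | starting material
2 | 4-[(4-methoxybenzyl)oxy]but-2-yn-1-ol | OCC#CCOCc1ccc(OC)cc1 | intermediate
3 | sodium alkenylalanate (five-membered O–Al chelate; Al on the carbon bearing CH2OPMB) | COCCO[Al-]1(OCCOC)OCC=C1COCc1ccc(OC)cc1.[Na+] | intermediate (not isolated)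
4 | (Z)-3-iodo-4-[(4-methoxybenzyl)oxy]but-2-en-1-ol | OC/C=C(\I)COCc1ccc(OC)cc1 | intermediate
5 | (Z)-triethyl({3-iodo-4-[(4-methoxybenzyl)oxy]but-2-en-1-yl}oxy)silane | CC[Si](CC)(CC)OC/C=C(\I)COCc1ccc(OC)cc1 | intermediate
6 | (S)-epichlorohydrin, (2S)-2-(chloromethyl)oxirane | ClC[C@@H]1CO1 | starting material
7 | alkenyllithium (Li in place of I in 5; geometry retained) | CC[Si](CC)(CC)OC/C=C(\[Li])COCc1ccc(OC)cc1 | intermediate (not isolated)
8 | (2S,4E)-1-chloro-4-{[(4-methoxybenzyl)oxy]methyl}-6-[(triethylsilyl)oxy]hex-4-en-2-ol | ClC[C@@H](O)C/C(COCc1ccc(OC)cc1)=C\CO[Si](CC)(CC)CC | intermediate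
9 | (2S)-2-[(2E)-2-{[(4-methoxybenzyl)oxy]methyl}-4-[(triethylsilyl)oxy]but-2-en-1-yl]oxirane | O1C[C@@H]1C/C(COCc2ccc(OC)cc2)=C\CO[Si](CC)(CC)CC | intermediate (not isolated)
10 | (3S,5E)-5-{[(4-methoxybenzyl)oxy]methyl}-7-[(triethylsilyl)oxy]hepta-1,5-dien-3-ol | C=C[C@@H](O)C/C(COCc1ccc(OC)cc1)=C\CO[Si](CC)(CC)CC | intermediate
11 | ethyl 2-(hydroxymethyl)acrylate | C=C(CO)C(=O)OCC | starting material
12 | ethyl 2-({[tert-butyl(dimethyl)silyl]oxy}methyl)acrylate | C=C(CO[Si](C)(C)C(C)(C)C)C(=O)OCC | intermediate
13 | 2-({[tert-butyl(dimethyl)silyl]oxy}methyl)acrylic acid | C=C(CO[Si](C)(C)C(C)(C)C)C(=O)O | intermediate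
14 | (3S,5E)-5-{[(4-methoxybenzyl)oxy]methyl}-7-[(triethylsilyl)oxy]hepta-1,5-dien-3-yl 2-({[tert-butyl(dimethyl)silyl]oxy}methyl)prop-2-enoate | C=C[C@@H](OC(=O)C(=C)CO[Si](C)(C)C(C)(C)C)C/C(COCc1ccc(OC)cc1)=C\CO[Si](CC)(CC)CC | intermediate
15 | (5S)-3-({[tert-butyl(dimethyl)silyl]oxy}methyl)-5-[(2E)-2-{[(4-methoxybenzyl)oxy]methyl}-4-[(triethylsilyl)oxy]but-2-en-1-yl]furan-2(5H)-one | O=C1O[C@@H](C/C(COCc2ccc(OC)cc2)=C\CO[Si](CC)(CC)CC)C=C1CO[Si](C)(C)C(C)(C)C | intermediate
16 | (2E,4S,6E)-2-({[tert-butyl(dimethyl)silyl]oxy}methyl)-6-{[(4-methoxybenzyl)oxy]methyl}-8-[(triethylsilyl)oxy]octa-2,6-diene-1,4-diol (C9-OH cis to C2) | OC/C(CO[Si](C)(C)C(C)(C)C)=C\[C@@H](O)C/C(COCc1ccc(OC)cc1)=C\CO[Si](CC)(CC)CC | intermediate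
17 | C9 methyl carbonate of 16 (free C2-OH) | COC(=O)OC/C(CO[Si](C)(C)C(C)(C)C)=C\[C@@H](O)C/C(COCc1ccc(OC)cc1)=C\CO[Si](CC)(CC)CC | intermediate
18 | C2 tert-butyldimethylsilyl ether of 17 | COC(=O)OC/C(CO[Si](C)(C)C(C)(C)C)=C\[C@@H](O[Si](C)(C)C(C)(C)C)C/C(COCc1ccc(OC)cc1)=C\CO[Si](CC)(CC)CC | intermediate
19 | C6 enal (2S; C3 cis to C6 on C4=C5; C9 carbonate cis to C2 on C1=C10) | COC(=O)OC/C(CO[Si](C)(C)C(C)(C)C)=C\[C@@H](O[Si](C)(C)C(C)(C)C)C/C(COCc1ccc(OC)cc1)=C\C=O | intermediate
20 | 4-methyl hydrogen itaconate | C=C(CC(=O)OC)C(=O)O | starting material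
21 | methyl 3-(hydroxymethyl)but-3-enoate | C=C(CO)CC(=O)OC | intermediate
22 | methyl 3-({[tert-butyl(dimethyl)silyl]oxy}methyl)but-3-enoate | C=C(CO[Si](C)(C)C(C)(C)C)CC(=O)OC | intermediate
23 | 3-({[tert-butyl(dimethyl)silyl]oxy}methyl)but-3-enoic acid | C=C(CO[Si](C)(C)C(C)(C)C)CC(=O)O | intermediate
24 | (S)-4-benzyl-1,3-thiazolidine-2-thione | S=C1N[C@@H](Cc2ccccc2)CS1 | starting material
25 | (S)-4-benzyl-3-[3-({[tert-butyl(dimethyl)silyl]oxy}methyl)but-3-enoyl]-1,3-thiazolidine-2-thione | C=C(CO[Si](C)(C)C(C)(C)C)CC(=O)N1[C@@H](Cc2ccccc2)CSC1=S | intermediate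
26 | (Z)-trichlorotitanium enolate of 25 | C=C(CO[Si](C)(C)C(C)(C)C)/C=C(\O[Ti](Cl)(Cl)Cl)N1[C@@H](Cc2ccccc2)CSC1=S | intermediate (not isolated)
27 | syn-aldol adduct: C8 thioimide, free C6-OH (2S, 6R, 7S; the C7 letter differs from the target's because C8 is a carboxyl carbon, the spatial arrangement is the target's) | S=C1SC[C@H](Cc2ccccc2)N1C(=O)[C@@H](C(=C)CO[Si](C)(C)C(C)(C)C)[C@H](O)/C=C(/COCc2ccc(OC)cc2)C[C@H](O[Si](C)(C)C(C)(C)C)/C=C(/CO[Si](C)(C)C(C)(C)C)COC(=O)OC | intermediate
28 | C8 Weinreb amide, free C6-OH | CON(C)C(=O)[C@@H](C(=C)CO[Si](C)(C)C(C)(C)C)[C@H](O)/C=C(/COCc1ccc(OC)cc1)C[C@H](O[Si](C)(C)C(C)(C)C)/C=C(/CO[Si](C)(C)C(C)(C)C)COC(=O)OC | intermediate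
29 | C8 Weinreb amide, C6 silyl ether, C9 methyl carbonate | CON(C)C(=O)[C@@H](C(=C)CO[Si](C)(C)C(C)(C)C)[C@H](O[Si](C)(C)C(C)(C)C)/C=C(/COCc1ccc(OC)cc1)C[C@H](O[Si](C)(C)C(C)(C)C)/C=C(/CO[Si](C)(C)C(C)(C)C)COC(=O)OC | intermediate
30 | C1 pinacolboronate (1S, 2S, 6R, 7S), C10=C9 methylene, C8 Weinreb amide | CON(C)C(=O)[C@@H](C(=C)CO[Si](C)(C)C(C)(C)C)[C@H](O[Si](C)(C)C(C)(C)C)/C=C(/COCc1ccc(OC)cc1)C[C@H](O[Si](C)(C)C(C)(C)C)[C@@H](B1OC(C)(C)C(C)(C)O1)C(=C)CO[Si](C)(C)C(C)(C)C | intermediate
31 | seco aldehyde, precursor of the key step (C8 aldehyde, (1S)-C1 pinacolboronate, 2S, 6R, 7S) | O=C[C@@H](C(=C)CO[Si](C)(C)C(C)(C)C)[C@H](O[Si](C)(C)C(C)(C)C)/C=C(/COCc1ccc(OC)cc1)C[C@H](O[Si](C)(C)C(C)(C)C)[C@@H](B1OC(C)(C)C(C)(C)O1)C(=C)CO[Si](C)(C)C(C)(C)C | intermediate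
32 | macrocyclic C8 pinacol borate ester | C=C(CO[Si](C)(C)C(C)(C)C)[C@H]1[C@H](O[Si](C)(C)C(C)(C)C)/C=C(/COCc2ccc(OC)cc2)C[C@H](O[Si](C)(C)C(C)(C)C)/C=C(/CO[Si](C)(C)C(C)(C)C)C[C@H]1OB1OC(C)(C)C(C)(C)O1 | intermediate (not isolated)
33 | cyclodeca-1(10),4-dien-8-ol, product of the key step (2S, 6R, 7R, 8R; both ring olefins ring-cis) | C=C(CO[Si](C)(C)C(C)(C)C)[C@H]1[C@H](O[Si](C)(C)C(C)(C)C)/C=C(/COCc2ccc(OC)cc2)C[C@H](O[Si](C)(C)C(C)(C)C)/C=C(/CO[Si](C)(C)C(C)(C)C)C[C@H]1O | intermediate
34 | C8 isovalerate of 33 | C=C(CO[Si](C)(C)C(C)(C)C)[C@H]1[C@H](O[Si](C)(C)C(C)(C)C)/C=C(/COCc2ccc(OC)cc2)C[C@H](O[Si](C)(C)C(C)(C)C)/C=C(/CO[Si](C)(C)C(C)(C)C)C[C@H]1OC(=O)CC(C)C | intermediate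
35 | C15 alcohol (C8 isovalerate, four silyl ethers) | C=C(CO[Si](C)(C)C(C)(C)C)[C@H]1[C@H](O[Si](C)(C)C(C)(C)C)/C=C(/CO)C[C@H](O[Si](C)(C)C(C)(C)C)/C=C(/CO[Si](C)(C)C(C)(C)C)C[C@H]1OC(=O)CC(C)C | intermediate
36 | C15 acetate (C8 isovalerate, four silyl ethers) | C=C(CO[Si](C)(C)C(C)(C)C)[C@H]1[C@H](O[Si](C)(C)C(C)(C)C)/C=C(/COC(C)=O)C[C@H](O[Si](C)(C)C(C)(C)C)/C=C(/CO[Si](C)(C)C(C)(C)C)C[C@H]1OC(=O)CC(C)C | intermediate
37 | tetraol (C2, C6, C12, C14 hydroxyls; C15 acetate; C8 isovalerate; target configuration) | C=C(CO)[C@H]1[C@H](O)/C=C(/COC(C)=O)C[C@H](O)/C=C(/CO)C[C@H]1OC(=O)CC(C)C | intermediate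
38 | C12,C14-dialdehyde with free C2 and C6 hydroxyls | C=C(C=O)[C@H]1[C@H](O)/C=C(/COC(C)=O)C[C@H](O)/C=C(/C=O)C[C@H]1OC(=O)CC(C)C | intermediate (not isolated)
39 | C12 lactol (both anomers), C14 enal | C=C1C(O)O[C@@H]2/C=C(/COC(C)=O)C[C@H](O)/C=C(/C=O)C[C@@H](OC(=O)CC(C)C)[C@@H]12 | intermediate (not isolated)
40 | CNP0524123.1 (2S, 6R, 7R, 8R) | C=C1C(=O)O[C@@H]2/C=C(/COC(C)=O)C[C@H](O)/C=C(/C=O)C[C@@H](OC(=O)CC(C)C)[C@@H]12 | target

## Step count and risk

Total step count: 28. Longest linear sequence: 22 steps (steps 1–5, 8–13, 18–28); the key step is the seventeenth of these.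

Least certain steps:

Step 23 (key step). Most likely failure: bimolecular allylboration (oligomers) outrunning a closure slowed by transannular strain in the bicyclic transition state; or closure through the chair with C2 equatorial, giving the ring-trans olefin and the C8 epimer; or, if closure is slow, loss of configuration at C7 of the aldehyde. The fallback uses only known reactions: it forms C8–C9 by the bimolecular allylboration and closes the ring at C6–C7 with chromium. It sets out from 18 and returns at 34. Copper-catalysed borylation of 18 under the conditions of step 21 gives the C1 pinacolboronate F1. This is added in toluene at room temperature to 4-chloro-3-(silyloxymethyl)but-2-enal F2 (made separately; either olefin isomer serves, since both lead to the same allylchromium) to give the (8R)-homoallylic alcohol F3 with C9 cis to C2 on C1=C10. Isovaleroylation gives the ester F4, and Swern oxidation of its triethylsilyl ether gives the C6 enal F5. CrCl2 with LiI under high dilution then joins C7 to C6 by γ-attack of the allylchromium, a closure known for ten-membered germacranolide rings, giving the macrocyclic C6 alcohol F6 with the C11=C13 methylene. Silylation with the silyl triflate gives 34. The cost is that C6 and C7 then depend on induction from C8 in the macrocyclic transition state.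

Step 21. Most likely failure: delivery of boron to the wrong face of C1 if the ligand and the C2 stereocentre oppose each other, or base-induced loss of the β-silyloxy group from the boronate. The fallback gives up control at C1 and corrects at C8. It sets out from 29 and returns at 34. The (1R)-boronate F7 (C1 epimer of 30) is reduced as in step 22 to the aldehyde F8. Its C2-axial chair closes to the same ring-cis olefin but the 8-epimeric alcohol F9. Mitsunobu esterification of F9 with isovaleric acid (PPh3, diisopropyl azodicarboxylate) inverts C8 and gives 34 directly, so both C1 epimers converge.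

Step 22. Most likely failure: transfer of the allyl group from boron to aluminium or over-reduction; elimination of the β-silyloxy group or conjugation of the aldehyde during work-up; bimolecular allylboration while the aldehyde is concentrated. The fallback carries C8 as a silyl ether and frees it by oxidation. It sets out from 27 and returns at 31. NaBH4 reduces the thioimide of 27 to the 1,3-diol F10. Et3SiCl at −40 °C silylates the primary hydroxyl (C8 triethylsilyl ether F11), and the silyl triflate protects O6 (F12). Borylation as in step 21 gives the boronate F13, and Swern oxidation of its primary triethylsilyl ether, directly in dilute solution, gives 31.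

Step 18. Most likely failure: reaction of the dienolate at its γ-carbon, isomerisation of the β,γ-unsaturated acyl group, retro-aldol cleavage, or Lewis-acid loss of the 4-methoxybenzyl ether. The fallback replaces the aldol by an asymmetric chromium allylation. It sets out from 19 and returns at 31. The allylic bromide F14 (made separately; either olefin isomer) and 19 are treated with CrCl2 and a chiral bis(oxazolinyl)carbazole ligand. γ-Attack of the allylchromium gives the anti adduct, which is the C8 triethylsilyl ether F11 of the preceding fallback, and this is taken on through F12 and F13 to 31.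

Step 28. Most likely failure: over-oxidation of the C2 carbinol to the enone, or incomplete oxidation of the lactol. The fallback stages the oxidation. It sets out from 36 and returns at 39. Buffered HF·pyridine at 0 °C removes only the two primary silyl ethers (C12,C14-diol F15), and MnO2 gives the bis-silylated dialdehyde F16 while C2 is still protected. HF·pyridine then frees O2 and O6, giving 38 and hence lactol 39, which Ag2CO3 on Celite, a lactol-selective oxidant, takes to 40.

## Further compounds

F1 | step 23 | C1 pinacolboronate from 18 (1S, 2S; C6 triethylsilyl ether) | C=C(CO[Si](C)(C)C(C)(C)C)[C@H](B1OC(C)(C)C(C)(C)O1)[C@@H](O[Si](C)(C)C(C)(C)C)C/C(COCc1ccc(OC)cc1)=C\CO[Si](CC)(CC)CC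
F2 | step 23 | 4-chloro-3-({[tert-butyl(dimethyl)silyl]oxy}methyl)but-2-enal (E/Z mixture; olefin geometry not specified) | O=CC=C(CCl)CO[Si](C)(C)C(C)(C)C
F3 | step 23 | (8R)-homoallylic alcohol from F1 and F2 (C9 cis to C2 on C1=C10) | ClCC(CO[Si](C)(C)C(C)(C)C)=C[C@H](O)C/C(CO[Si](C)(C)C(C)(C)C)=C\[C@@H](O[Si](C)(C)C(C)(C)C)C/C(COCc1ccc(OC)cc1)=C\CO[Si](CC)(CC)CC
F4 | step 23 | C8 isovalerate of F3 | ClCC(CO[Si](C)(C)C(C)(C)C)=C[C@H](OC(=O)CC(C)C)C/C(CO[Si](C)(C)C(C)(C)C)=C\[C@@H](O[Si](C)(C)C(C)(C)C)C/C(COCc1ccc(OC)cc1)=C\CO[Si](CC)(CC)CC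
F5 | step 23 | C6 enal with C13 allylic chloride | ClCC(CO[Si](C)(C)C(C)(C)C)=C[C@H](OC(=O)CC(C)C)C/C(CO[Si](C)(C)C(C)(C)C)=C\[C@@H](O[Si](C)(C)C(C)(C)C)C/C(COCc1ccc(OC)cc1)=C\C=O
F6 | step 23 | macrocycle with free C6 hydroxyl (34 without its O6 silyl group) | C=C(CO[Si](C)(C)C(C)(C)C)[C@H]1[C@H](O)/C=C(/COCc2ccc(OC)cc2)C[C@H](O[Si](C)(C)C(C)(C)C)/C=C(/CO[Si](C)(C)C(C)(C)C)C[C@H]1OC(=O)CC(C)C
F7 | step 21 | (1R)-C1 pinacolboronate, C1 epimer of 30 | CON(C)C(=O)[C@@H](C(=C)CO[Si](C)(C)C(C)(C)C)[C@H](O[Si](C)(C)C(C)(C)C)/C=C(/COCc1ccc(OC)cc1)C[C@H](O[Si](C)(C)C(C)(C)C)[C@H](B1OC(C)(C)C(C)(C)O1)C(=C)CO[Si](C)(C)C(C)(C)C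
F8 | step 21 | (1R)-seco aldehyde, C1 epimer of 31 | O=C[C@@H](C(=C)CO[Si](C)(C)C(C)(C)C)[C@H](O[Si](C)(C)C(C)(C)C)/C=C(/COCc1ccc(OC)cc1)C[C@H](O[Si](C)(C)C(C)(C)C)[C@H](B1OC(C)(C)C(C)(C)O1)C(=C)CO[Si](C)(C)C(C)(C)C
F9 | step 21 | 8-epi-33 | C=C(CO[Si](C)(C)C(C)(C)C)[C@H]1[C@H](O[Si](C)(C)C(C)(C)C)/C=C(/COCc2ccc(OC)cc2)C[C@H](O[Si](C)(C)C(C)(C)C)/C=C(/CO[Si](C)(C)C(C)(C)C)C[C@@H]1O
F10 | step 22 | C6,C8-diol from reduction of 27 | OC[C@@H](C(=C)CO[Si](C)(C)C(C)(C)C)[C@H](O)/C=C(/COCc1ccc(OC)cc1)C[C@H](O[Si](C)(C)C(C)(C)C)/C=C(/CO[Si](C)(C)C(C)(C)C)COC(=O)OC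
F11 | step 22 | C8 triethylsilyl ether with free C6 hydroxyl | CC[Si](CC)(CC)OC[C@@H](C(=C)CO[Si](C)(C)C(C)(C)C)[C@H](O)/C=C(/COCc1ccc(OC)cc1)C[C@H](O[Si](C)(C)C(C)(C)C)/C=C(/CO[Si](C)(C)C(C)(C)C)COC(=O)OC
F12 | step 22 | C8 triethylsilyl ether, C6 tert-butyldimethylsilyl ether, C9 carbonate | CC[Si](CC)(CC)OC[C@@H](C(=C)CO[Si](C)(C)C(C)(C)C)[C@H](O[Si](C)(C)C(C)(C)C)/C=C(/COCc1ccc(OC)cc1)C[C@H](O[Si](C)(C)C(C)(C)C)/C=C(/CO[Si](C)(C)C(C)(C)C)COC(=O)OC
F13 | step 22 | (1S)-C1 pinacolboronate with C8 triethylsilyl ether | CC[Si](CC)(CC)OC[C@@H](C(=C)CO[Si](C)(C)C(C)(C)C)[C@H](O[Si](C)(C)C(C)(C)C)/C=C(/COCc1ccc(OC)cc1)C[C@H](O[Si](C)(C)C(C)(C)C)[C@@H](B1OC(C)(C)C(C)(C)O1)C(=C)CO[Si](C)(C)C(C)(C)C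
F14 | step 18 | 1-bromo-2-({[tert-butyl(dimethyl)silyl]oxy}methyl)-4-[(triethylsilyl)oxy]but-2-ene (E/Z mixture; olefin geometry not specified) | BrCC(CO[Si](C)(C)C(C)(C)C)=CCO[Si](CC)(CC)CC
F15 | step 28 | C12,C14-diol with C2 and C6 silyl ethers | C=C(CO)[C@H]1[C@H](O[Si](C)(C)C(C)(C)C)/C=C(/COC(C)=O)C[C@H](O[Si](C)(C)C(C)(C)C)/C=C(/CO)C[C@H]1OC(=O)CC(C)C
F16 | step 28 | C12,C14-dialdehyde with C2 and C6 silyl ethers | C=C(C=O)[C@H]1[C@H](O[Si](C)(C)C(C)(C)C)/C=C(/COC(C)=O)C[C@H](O[Si](C)(C)C(C)(C)C)/C=C(/C=O)C[C@H]1OC(=O)CC(C)C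
A1 | alternative 1 | cyclodecadienyl triflate (ring-cis C4=C5, ring-trans C1=C10 enol triflate; C2 and C15 4-methoxybenzyl ethers; C6 and C12 tert-butyldimethylsilyl ethers; C8 triethylsilyl ether) | C=C(CO[Si](C)(C)C(C)(C)C)[C@H]1[C@H](O[Si](C)(C)C(C)(C)C)/C=C(/COCc2ccc(OC)cc2)C[C@H](OCc2ccc(OC)cc2)/C=C(\OS(=O)(=O)C(F)(F)F)C[C@H]1O[Si](CC)(CC)CC
A2 | alternative 2 | cyclodecadienol with free C6 hydroxyl and 8-epi methoxymethyl ether (C12 triethylsilyl, C15 and C2 tert-butyldimethylsilyl, C14 tert-butyldiphenylsilyl ethers) | C=C(CO[Si](CC)(CC)CC)[C@H]1[C@H](O)/C=C(/CO[Si](C)(C)C(C)(C)C)C[C@H](O[Si](C)(C)C(C)(C)C)/C=C(/CO[Si](c2ccccc2)(c2ccccc2)C(C)(C)C)C[C@@H]1OCOC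
A3 | alternative 3 | macrocyclic lactone with free C2 hydroxyl and C14 tert-butyldimethylsilyl ether | C=C1C(=O)O[C@@H]2/C=C(/COC(C)=O)C[C@H](O)/C=C(/CO[Si](C)(C)C(C)(C)C)C[C@@H](OC(=O)CC(C)C)[C@@H]12
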